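**Retrosynthetic overview**
- Last bond broken: the 4'-O-benzyl ether (hydrogenolysis); it is a protecting group only.
- Key disconnection: the C6–O bond. The 5,6-catechol comes from a 5-hydroxy-7-methoxyflavone by chelate-directed ortho C–H hydroxylation, through the 5,6-ortho-quinone.
- Pyran-4-one ring (O1–C2 bond): iodine/DMSO oxidative cyclization of a 2',6'-dihydroxychalcone.
- Chalcone: Claisen–Schmidt condensation of 2',6'-dihydroxy-4'-methoxyacetophenone with 4-benzyloxy-2,5-dimethoxybenzaldehyde, the latter made by benzylation of the hydroxy aldehyde.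
- Ring order: both benzene rings are bought; the pyranone is the only ring built (step 3).

Assumption: the target has no stereocentre (achiral flavone), so no stereocontrol is needed; 4-hydroxy-2,5-dimethoxybenzaldehyde and 2',6'-dihydroxy-4'-methoxyacetophenone are taken as catalogue compounds.

**Step 1**
Reactants: 1 4-hydroxy-2,5-dimethoxybenzaldehyde
Product: 2 4-(benzyloxy)-2,5-dimethoxybenzaldehyde
Conditions: BnBr (1.1 equiv), K2CO3 (1.5 equiv), DMF, 60 °C, 3 h
Reagents that add atoms: benzyl bromide, BrCc1ccccc1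
Why: Williamson ether synthesis (SN2 of the phenoxide on benzyl bromide); the aldehyde is inert to K2CO3/DMF, and the benzyl group masks the only B-ring phenol for step 4.

**Step 2**
Reactants: 2 4-(benzyloxy)-2,5-dimethoxybenzaldehyde; 3 1-(2,6-dihydroxy-4-methoxyphenyl)ethan-1-one
Product: 4 (E)-3-[4-(benzyloxy)-2,5-dimethoxyphenyl]-1-(2,6-dihydroxy-4-methoxyphenyl)prop-2-en-1-one
Conditions: KOH (50% aq., 10 equiv), EtOH, 0 °C → rt, 48 h; then 2 M HCl
Reagents that add atoms: none
Why: Claisen–Schmidt (crossed aldol) condensation in which the aldehyde has no α-hydrogen and the methyl ketone is the only enolisable partner; E1cB dehydration gives the thermodynamic E-enone and the benzyl ether is base-stable.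

**Step 3**
Reactants: 4 (E)-3-[4-(benzyloxy)-2,5-dimethoxyphenyl]-1-(2,6-dihydroxy-4-methoxyphenyl)prop-2-en-1-one
Product: 6 2-[4-(benzyloxy)-2,5-dimethoxyphenyl]-5-hydroxy-7-methoxy-4H-chromen-4-one, via flavanone 5 (not isolated)
Conditions: I2 (10 mol %), DMSO, 120 °C, 3 h
Reagents that add atoms: none
Why: Iodine/DMSO oxidative cyclization of a 2'-hydroxychalcone: 6-endo oxa-Michael closure forms the O1–C2 bond (the two phenols are equivalent, so only one regioisomer is possible), α-iodination/HI elimination aromatizes the pyranone and destroys the transient C2 stereocentre, and DMSO re-oxidizes HI to I2.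

**Step 4**
Reactants: 6 2-[4-(benzyloxy)-2,5-dimethoxyphenyl]-5-hydroxy-7-methoxy-4H-chromen-4-one
Product: 8 2-[4-(benzyloxy)-2,5-dimethoxyphenyl]-5,6-dihydroxy-7-methoxy-4H-chromen-4-one, via ortho-quinone 7 (not isolated)
Conditions: Ti(OiPr)4 (20 mol %), 4 Å MS, CH2Cl2, rt, 30 min; TBHP (5.5 M in decane, 2.2 equiv), −20 °C → rt; then aq. Na2S2O4, EtOAc, rt
Reagents that add atoms: tert-butyl hydroperoxide, CC(C)(C)OO
Why: Proposed new method: the 5-OH/4-C=O pair binds Ti(IV) as a six-membered ketophenolate chelate (the site that Al and Zr shift reagents bind in flavonoids), tert-butyl hydroperoxide joins the same metal as an η2-alkylperoxide, and its electrophilic oxygen is delivered intramolecularly to C6, the only ortho C–H of the bound phenolate and the most electron-rich ring carbon (ortho to O5 and OMe, para to O1), forming the C6–O bond; the Ti catecholate is oxidized on to the ortho-quinone, which leaves the metal so Ti turns over, and dithionite returns the catechol, while the benzylated B ring offers no second phenol to bind titanium; the closest known reaction type is the Ti- or Zr-alkoxide/TBHP ortho-oxidation of simple non-chelated phenols and naphthols to ortho-quinones, together with the directed oxygen transfer of Ti–alkylperoxides in allylic-alcohol epoxidation, neither shown on a hydrogen-bonded peri-hydroxycarbonyl phenol of a flavone.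

**Step 5**
Reactants: 8 2-[4-(benzyloxy)-2,5-dimethoxyphenyl]-5,6-dihydroxy-7-methoxy-4H-chromen-4-one
Product: 9 2-(4-hydroxy-2,5-dimethoxyphenyl)-5,6-dihydroxy-7-methoxy-4H-chromen-4-one
Conditions: H2 (1 atm), 10% Pd/C, EtOAc/MeOH 1:1, rt, 2 h; filtration under N2
Reagents that add atoms: none
Why: Heterogeneous hydrogenolysis of the benzyl aryl ether; the flavone C2=C3 bond (part of the aromatic pyranone) and the three methyl ethers are inert at 1 atm and room temperature.

**Compound list**
1 | 4-hydroxy-2,5-dimethoxybenzaldehyde | COc1cc(C=O)c(OC)cc1O | starting material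
2 | 4-(benzyloxy)-2,5-dimethoxybenzaldehyde | COc1cc(C=O)c(OC)cc1OCc1ccccc1 | intermediate
3 | 1-(2,6-dihydroxy-4-methoxyphenyl)ethan-1-one | CC(=O)c1c(O)cc(OC)cc1O | starting material
4 | (E)-3-[4-(benzyloxy)-2,5-dimethoxyphenyl]-1-(2,6-dihydroxy-4-methoxyphenyl)prop-2-en-1-one | COc1cc(O)c(C(=O)/C=C/c2cc(OC)c(OCc3ccccc3)cc2OC)c(O)c1 | intermediate
5 | rac-2-[4-(benzyloxy)-2,5-dimethoxyphenyl]-5-hydroxy-7-methoxy-2,3-dihydro-4H-chromen-4-one (racemic, not isolated) | COc1cc(O)c2c(c1)OC(c1cc(OC)c(OCc3ccccc3)cc1OC)CC2=O | intermediate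
6 | 2-[4-(benzyloxy)-2,5-dimethoxyphenyl]-5-hydroxy-7-methoxy-4H-chromen-4-one | COc1cc(O)c2c(c1)oc(-c1cc(OC)c(OCc3ccccc3)cc1OC)cc2=O | intermediate
7 | 2-[4-(benzyloxy)-2,5-dimethoxyphenyl]-7-methoxy-4H-chromene-4,5,6-trione (not isolated) | COC1=CC2=C(C(=O)C=C(O2)c2cc(OC)c(OCc3ccccc3)cc2OC)C(=O)C1=O | intermediate
8 | 2-[4-(benzyloxy)-2,5-dimethoxyphenyl]-5,6-dihydroxy-7-methoxy-4H-chromen-4-one | COc1cc2oc(-c3cc(OC)c(OCc4ccccc4)cc3OC)cc(=O)c2c(O)c1O | intermediate
9 | 2-(4-hydroxy-2,5-dimethoxyphenyl)-5,6-dihydroxy-7-methoxy-4H-chromen-4-one (CNP0310413.0, achiral) | COc1cc(-c2cc(=O)c3c(O)c(O)c(OC)cc3o2)c(OC)cc1O | target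

**Step count**
Total steps: 5. Longest linear sequence: 5 (1 → 2 → 4 → 6 → 8 → 9; ketone 3 enters at step 2).

**Three steps most likely to fail**

Step 4, the new step. The chelated phenolate may be too weak a nucleophile for the titanium peroxide, oxidation may stray to C8, or the ortho-quinone may be over-oxidized before reduction. The fallback uses known chemistry; it sets out from flavone 6 and comes back at target 9, skipping 7 and 8. Electrophilic iodination ortho to the free 5-OH (benzyltrimethylammonium dichloroiodate, CaCO3, CH2Cl2/MeOH, rt) gives 2-[4-(benzyloxy)-2,5-dimethoxyphenyl]-5-hydroxy-6-iodo-7-methoxy-4H-chromen-4-one F1. Copper-catalysed Ullmann-type C–O coupling with benzyl alcohol (CuI, 3,4,7,8-tetramethyl-1,10-phenanthroline, Cs2CO3, toluene, 110 °C) gives 6-(benzyloxy)-2-[4-(benzyloxy)-2,5-dimethoxyphenyl]-5-hydroxy-7-methoxy-4H-chromen-4-one F2. Hydrogenolysis of both benzyl ethers (H2, Pd/C) then gives 9.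

Step 2. The dianion of the doubly hydrogen-bonded ketone 3 is a sluggish nucleophile and the electron-rich aldehyde 2 a poor electrophile, so conversion may stall. The fallback replaces the aldol logic by acyl transfer (Baker–Venkataraman type); it sets out from 2 and 3 and comes back at flavone 6, skipping 4 and 5. Pinnick oxidation of 2 (NaClO2, NaH2PO4, 2-methyl-2-butene, tBuOH/H2O) gives 4-(benzyloxy)-2,5-dimethoxybenzoic acid F3. Oxalyl chloride with catalytic DMF gives 4-(benzyloxy)-2,5-dimethoxybenzoyl chloride F4. C-acylation of the trianion of 3 (LiHMDS, 4 equiv, THF, −78 °C → rt) gives 1-[4-(benzyloxy)-2,5-dimethoxyphenyl]-3-(2,6-dihydroxy-4-methoxyphenyl)propane-1,3-dione F5. Cyclodehydration (AcOH, cat. H2SO4, 95 °C) closes the pyranone to 6.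

Step 3. Iodine may iodinate the phloroglucinol-type ring, or HI at 120 °C may nick the benzyl ether. The fallback separates ring closure from oxidation and uses no iodine; it sets out from chalcone 4 and comes back at flavone 6. Isomerization with NaOAc in refluxing EtOH gives flavanone 5, this time isolated, and DDQ in refluxing dioxane dehydrogenates it to 6. No compound outside the list is made (F0).

**Further compounds**
F1 | step 4 | 2-[4-(benzyloxy)-2,5-dimethoxyphenyl]-5-hydroxy-6-iodo-7-methoxy-4H-chromen-4-one | COc1cc2oc(-c3cc(OC)c(OCc4ccccc4)cc3OC)cc(=O)c2c(O)c1I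
F2 | step 4 | 6-(benzyloxy)-2-[4-(benzyloxy)-2,5-dimethoxyphenyl]-5-hydroxy-7-methoxy-4H-chromen-4-one | COc1cc2oc(-c3cc(OC)c(OCc4ccccc4)cc3OC)cc(=O)c2c(O)c1OCc1ccccc1
F3 | step 2 | 4-(benzyloxy)-2,5-dimethoxybenzoic acid | COc1cc(C(=O)O)c(OC)cc1OCc1ccccc1
F4 | step 2 | 4-(benzyloxy)-2,5-dimethoxybenzoyl chloride | COc1cc(C(Cl)=O)c(OC)cc1OCc1ccccc1
F5 | step 2 | 1-[4-(benzyloxy)-2,5-dimethoxyphenyl]-3-(2,6-dihydroxy-4-methoxyphenyl)propane-1,3-dione | COc1cc(O)c(C(=O)CC(=O)c2cc(OC)c(OCc3ccccc3)cc2OC)c(O)c1
F0 | step 3 | none | none
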